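Both halves of the target carry the same avarane bicycle, whose ring B (C5, C6, C7, C8, C9, C10) holds the adjacent stereocentres C8 (CH–CH3) and quaternary C9. The route cuts the C8–C9 bond in each: a ring-A-fused δ-lactone (O–C6, carbonyl carbon on C9, fusion at C5–C10) with an (E)-propenyl group on C6 and the arylmethyl group on C9 is converted into its silyl ketene acetal, and one boat-type Ireland–Claisen shift then closes ring B, sets C8 and C9 together and leaves the former lactone carbonyl as the carbon that becomes the C9 methyl. Quinone and aminoresorcylate halves are made the same way from one lactone and joined last.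

Key step: step 10

**Remarks**

- Positions are cited in the terpenoid numbering of the decalin (C1–C10; C5 and C10 are the fusion carbons, C9 carries the arylmethyl group).
- Compound 1 is the six-membered enone C7H10O, SMILES CC1=CCCCC1=O; its carbonyl carbon becomes C4, its methyl-bearing carbon C5 and its β-carbon C10, so that all six ring carbons end up in ring A.
- "Av" is the (1R,2S,4aS,8aS)-1,2,4a,5-tetramethyl-1,2,3,4,4a,7,8,8a-octahydronaphthalen-1-yl group of the target; "ΔAv" is the corresponding 1,2,4a,7,8,8a-hexahydro group with the additional C6=C7 alkene.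
- Assumption: the (S)-prolinol-derived catalyst of step 1 is taken to give the (10S) adduct; if the sense of induction is the opposite, its enantiomer is used.
- Assumption: the silyl ketene acetal 2 and 5-bromo-2,4-dihydroxybenzaldehyde 31 are taken as purchased reagents.
- C9 of the two alkylated lactones is left undefined because both epimers give the same ketene acetal.

**Route**

Step 1
Reactants: 1 2-methylcyclohex-2-en-1-one; 2 1-methoxy-1-(trimethylsilyloxy)ethene
Product: 3 methyl 2-[(1S)-2-methyl-3-(trimethylsilyloxy)cyclohex-2-en-1-yl]acetate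
Conditions: B-(o-tolyl)oxazaborolidine from (S)-diphenylprolinol, Tf2NH (10 mol% each), Ph3PO (20 mol%), toluene, −20 °C; non-aqueous work-up
Reagents that add atoms: none
Why: Enantioselective Mukaiyama–Michael addition, in which the chiral oxazaborolidinium ion activates the enone and exposes one face of C10 to the ketene acetal (this sets C10), while transfer of the silyl group to the enolate oxygen leaves the C4–C5 enol ether regiodefined for step 2.

Step 2
Reactants: 3 methyl 2-[(1S)-2-methyl-3-(trimethylsilyloxy)cyclohex-2-en-1-yl]acetate; 4 (E)-but-2-enal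
Product: 8 methyl 2-[(1S,2R)-2-methyl-3-oxo-2-[(1R,2E)-1-(triethylsilyloxy)but-2-en-1-yl]cyclohexyl]acetate, via potassium enolate 5 (not isolated), via chlorozinc enolate 6 (not isolated), via chlorozinc aldolate 7 (not isolated)
Conditions: KOtBu, THF, −78 → −40 °C; ZnCl2, −78 °C; 4, −78 °C; 2,6-lutidine, Et3SiOTf, −78 → −40 °C
Reagents that add atoms: triethylsilyl trifluoromethanesulfonate, CC[Si](CC)(CC)OS(=O)(=O)C(F)(F)F
Why: Alkoxide-mediated desilylation frees the C5 enolate without harming the ester, and its zinc enolate undergoes an aldol addition through a closed chair (Zimmerman–Traxler) on the ring face opposite the C10 side chain, which sets C5 and, because the C5 methyl group is cis to the enolate oxygen, places the C6 oxygen syn to that methyl group, while silylation of the aldolate in the same flask blocks retro-aldol cleavage.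

Step 3
Reactants: 8 methyl 2-[(1S,2R)-2-methyl-3-oxo-2-[(1R,2E)-1-(triethylsilyloxy)but-2-en-1-yl]cyclohexyl]acetate
Product: 10 methyl 2-[(1S,6R)-6-methyl-6-[(1R,2E)-1-(triethylsilyloxy)but-2-en-1-yl]-5-(trifluoromethylsulfonyloxy)cyclohex-4-en-1-yl]acetate, via potassium enolate 9 (not isolated)
Conditions: KN(SiMe3)2, THF, −78 °C; PhNTf2, −78 → 0 °C
Reagents that add atoms: N-phenylbis(trifluoromethanesulfonimide), O=S(=O)(N(c1ccccc1)S(=O)(=O)C(F)(F)F)C(F)(F)F
Why: Enol triflate formation, in which the ketone can be deprotonated only at C3 because C5 is quaternary and the ester α-hydrogens are markedly less acidic, and PhNTf2 sulfonylates the enolate oxygen with no stereocentre involved.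

Step 4
Reactants: 10 methyl 2-[(1S,6R)-6-methyl-6-[(1R,2E)-1-(triethylsilyloxy)but-2-en-1-yl]-5-(trifluoromethylsulfonyloxy)cyclohex-4-en-1-yl]acetate
Product: 11 methyl 2-[(1S,6S)-5,6-dimethyl-6-[(1R,2E)-1-(triethylsilyloxy)but-2-en-1-yl]cyclohex-4-en-1-yl]acetate
Conditions: MeZnCl, Pd(PPh3)4 (5 mol%), THF, 50 °C
Reagents that add atoms: methylzinc chloride, C[Zn]Cl
Why: Negishi cross-coupling of the enol triflate puts the methyl group on C4, and it is run at this stage because the allylic oxygen is still a silyl ether that zerovalent palladium cannot ionise.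

Step 5
Reactants: 11 methyl 2-[(1S,6S)-5,6-dimethyl-6-[(1R,2E)-1-(triethylsilyloxy)but-2-en-1-yl]cyclohex-4-en-1-yl]acetate
Product: 13 (1R,4aS,8aS)-8,8a-dimethyl-1-[(1E)-prop-1-en-1-yl]-1,4,4a,5,6,8a-hexahydro-3H-isochromen-3-one, via tetrabutylammonium alkoxide 12 (not isolated)
Conditions: Bu4NF, THF, 0 → 25 °C
Reagents that add atoms: none
Why: Fluoride desilylation gives the C6 alkoxide, which closes the δ-lactone by intramolecular transesterification of the methyl ester (lactonisation) with C5, C6 and C10 untouched, so that the ring fusion is trans and the propenyl group lies trans to the C5 methyl group.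

Step 6
Reactants: 14 1,2,4,5-tetramethoxybenzene
Product: 16 (2,3,5,6-tetramethoxyphenyl)methanol, via aryllithium 15 (not isolated)
Conditions: n-BuLi, TMEDA, THF, 0 °C; (CH2O)n, 0 → 25 °C
Reagents that add atoms: formaldehyde (from paraformaldehyde), C=O
Why: Directed ortho-lithiation between two methoxy groups followed by addition of the aryllithium to formaldehyde gives the benzylic alcohol.

Step 7
Reactants: 16 (2,3,5,6-tetramethoxyphenyl)methanol
Product: 17 3-(bromomethyl)-1,2,4,5-tetramethoxybenzene
Conditions: PBr3, CH2Cl2, 0 °C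
Reagents that add atoms: phosphorus tribromide, BrP(Br)Br
Why: Substitution of the benzylic hydroxyl group by bromide with PBr3 gives the alkylating agent.

Step 8
Reactants: 13 (1R,4aS,8aS)-8,8a-dimethyl-1-[(1E)-prop-1-en-1-yl]-1,4,4a,5,6,8a-hexahydro-3H-isochromen-3-one; 17 3-(bromomethyl)-1,2,4,5-tetramethoxybenzene
Product: 19 (1R,4aS,8aS)-8,8a-dimethyl-1-[(1E)-prop-1-en-1-yl]-4-(2,3,5,6-tetramethoxybenzyl)-1,4,4a,5,6,8a-hexahydro-3H-isochromen-3-one (C9 epimers), via lithium enolate 18 (not isolated)
Conditions: LiN(iPr)2, THF, −78 °C; 17, DMPU, −78 → −40 °C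
Reagents that add atoms: none
Why: Enolate C-alkylation of the lactone with the benzylic bromide attaches the arylmethyl group to C9, whose configuration does not matter because this carbon becomes trigonal again in step 9.

Step 9
Reactants: 19 the C9-(2,3,5,6-tetramethoxybenzyl) lactone
Product: 21 tert-butyldimethylsilyl ketene acetal of 19 (C9=C(OSi) in the lactone ring), via lithium enolate 20 (not isolated)
Conditions: LiN(iPr)2, THF, −78 °C; t-BuMe2SiCl, DMPU, −78 → 0 °C; pentane, filtration
Reagents that add atoms: tert-butyldimethylsilyl chloride, CC(C)(C)[Si](C)(C)Cl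
Why: O-Silylation of the lactone enolate gives the ketene acetal, whose double-bond geometry is fixed by the ring, and the tert-butyldimethylsilyl group is chosen in place of a trimethylsilyl group so that the acetal survives isolation and prolonged heating.

Step 10
Reactants: 21 tert-butyldimethylsilyl ketene acetal of 19
Product: 23 (1S,2S,4aS,8aR)-2,4a,5-trimethyl-1-(2,3,5,6-tetramethoxybenzyl)-1,2,4a,7,8,8a-hexahydronaphthalene-1-carboxylic acid, via silyl ester 22 (not isolated)
Conditions: toluene, 110 °C; then 1 M HCl, THF, 25 °C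
Reagents that add atoms: none
Why: Heating triggers a concerted suprafacial [3,3]-sigmatropic shift of the array C9=C(OSi)–O–C6–C7=C8, in which C8 bonds to C9 while the C6–O bond breaks and the C6=C7 alkene appears, and the silyl ester formed is hydrolysed on work-up. The closest known reaction is the Ireland–Claisen rearrangement of lactone silyl ketene acetals that carry an alkenyl group on the carbinol carbon, which gives cycloalkene carboxylic acids. Ring B (C5, C6, C7, C8, C9, C10) closes as the chain is passed from oxygen to carbon across the δ-lactone, and the C5–C10 link between the termini allows only a boat-like, bicyclo[2.2.2]octane-type transition state. C9 is controlled by the C6 centre made in step 2: the propenyl group sits on the lactone face opposite the C5 methyl group and delivers C8 to that face of C9, so the carboxyl carbon stays on the methyl face and the arylmethyl group ends trans to it. C8 is controlled by the (E)-alkene, which in the enforced boat places its methyl group cis to the carboxyl group. The step needs boat over chair and an unchanged alkene geometry, both secured by the ring tether and the ring-fixed ketene acetal, and the robust silyl group tolerates the temperature that the strained trans-fused array may demand.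

Step 11
Reactants: 23 the C9 carboxylic acid
Product: 24 [(1S,2S,4aS,8aR)-2,4a,5-trimethyl-1-(2,3,5,6-tetramethoxybenzyl)-1,2,4a,7,8,8a-hexahydronaphthalen-1-yl]methanol
Conditions: LiAlH4, THF, 0 → 65 °C
Reagents that add atoms: none
Why: Hydride reduction of the hindered carboxylic acid with LiAlH4 gives the neopentyl-type primary alcohol while the alkenes and aryl ethers stay untouched.

Step 12
Reactants: 24 the C9 hydroxymethyl compound
Product: 25 (1S,2S,4aS,8aR)-2,4a,5-trimethyl-1-(2,3,5,6-tetramethoxybenzyl)-1,2,4a,7,8,8a-hexahydronaphthalene-1-carbaldehyde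
Conditions: Dess–Martin periodinane, CH2Cl2, 0 → 25 °C
Reagents that add atoms: none
Why: Dess–Martin oxidation gives the aldehyde, which cannot epimerise because its α-carbon C9 is quaternary.

Step 13
Reactants: 25 the C9 aldehyde
Product: 27 3-(ΔAv-methyl)-1,2,4,5-tetramethoxybenzene, via hydrazone 26 (not isolated)
Conditions: N2H4·H2O, KOH, diethylene glycol, 130 → 200 °C
Reagents that add atoms: none
Why: Wolff–Kishner reduction (Huang–Minlon procedure) turns the aldehyde through its hydrazone into the C9 methyl group and avoids any substitution at the neopentyl carbon.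

Step 14
Reactants: 27 3-(ΔAv-methyl)-1,2,4,5-tetramethoxybenzene
Product: 28 3-(Av-methyl)-1,2,4,5-tetramethoxybenzene
Conditions: H2 (4 bar), RhCl(PPh3)3 (10 mol%), benzene–EtOH, 40 °C
Reagents that add atoms: none
Why: Homogeneous hydrogenation with RhCl(PPh3)3 should reduce the cis-disubstituted C6=C7 alkene far faster than the trisubstituted C3=C4 alkene next to quaternary C5, and no stereocentre is formed.

Step 15
Reactants: 28 3-(Av-methyl)-1,2,4,5-tetramethoxybenzene
Product: 29 3-(Av-methyl)-2,5-dimethoxy-1,4-benzoquinone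
Conditions: (NH4)2Ce(NO3)6, MeCN–H2O, 0 °C
Reagents that add atoms: water, O
Why: Oxidative demethylation with (NH4)2Ce(NO3)6 converts a para pair of methoxy groups of the electron-rich arene into the quinone carbonyls, and the symmetry of the arene makes both possible pairs give the same quinone.

Step 16
Reactants: 29 3-(Av-methyl)-2,5-dimethoxy-1,4-benzoquinone
Product: 30 3-(Av-methyl)-2-hydroxy-5-methoxy-1,4-benzoquinone
Conditions: KOH, MeOH–H2O, 25 °C; then 1 M HCl
Reagents that add atoms: potassium hydroxide, [K+].[OH-]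
Why: Hydrolysis of a vinylogous ester by addition–elimination of hydroxide, in which the methoxy group flanked by the alkyl substituent is twisted out of conjugation and should be replaced first, giving the 2-hydroxy-5-methoxy pattern.

Step 17
Reactants: 31 5-bromo-2,4-dihydroxybenzaldehyde
Product: 32 5-bromo-2,4-bis(methoxymethoxy)benzaldehyde
Conditions: MeOCH2Cl, iPr2NEt, CH2Cl2, 0 → 40 °C
Reagents that add atoms: chloromethyl methyl ether, COCCl
Why: Double O-alkylation of the phenols (methoxymethyl ether protection) gives a mask that is stable to base and hydride and labile to acid.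

Step 18
Reactants: 32 5-bromo-2,4-bis(methoxymethoxy)benzaldehyde
Product: 33 [5-bromo-2,4-bis(methoxymethoxy)phenyl]methanol
Conditions: NaBH4, MeOH, 0 °C
Reagents that add atoms: none
Why: Borohydride reduction of the aldehyde gives the benzylic alcohol.

Step 19
Reactants: 33 [5-bromo-2,4-bis(methoxymethoxy)phenyl]methanol
Product: 34 1-bromo-5-(bromomethyl)-2,4-bis(methoxymethoxy)benzene
Conditions: CBr4, PPh3, CH2Cl2, 0 °C
Reagents that add atoms: tetrabromomethane, BrC(Br)(Br)Br
Why: Appel bromination converts the benzylic alcohol into the bromide under neutral conditions that spare the acetal groups.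

Step 20
Reactants: 13 (1R,4aS,8aS)-8,8a-dimethyl-1-[(1E)-prop-1-en-1-yl]-1,4,4a,5,6,8a-hexahydro-3H-isochromen-3-one; 34 1-bromo-5-(bromomethyl)-2,4-bis(methoxymethoxy)benzene
Product: 36 (1R,4aS,8aS)-4-[5-bromo-2,4-bis(methoxymethoxy)benzyl]-8,8a-dimethyl-1-[(1E)-prop-1-en-1-yl]-1,4,4a,5,6,8a-hexahydro-3H-isochromen-3-one (C9 epimers), via sodium enolate 35 (not isolated)
Conditions: NaN(SiMe3)2, THF, −78 °C; 34, −78 → −40 °C
Reagents that add atoms: none
Why: Enolate C-alkylation of the lactone, run here through the sodium enolate, which is nucleophilic enough to take up the benzylic bromide without a polar additive and is made with a hindered silylamide base that cannot metalate the bromoarene, attaches the second arylmethyl group to C9, whose configuration is again erased in the next step.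

Step 21
Reactants: 36 the C9-[5-bromo-2,4-bis(methoxymethoxy)benzyl] lactone
Product: 38 tert-butyldimethylsilyl ketene acetal of 36, via lithium enolate 37 (not isolated)
Conditions: LiN(iPr)2, THF, −78 °C; t-BuMe2SiCl, DMPU, −78 → 0 °C; pentane, filtration
Reagents that add atoms: tert-butyldimethylsilyl chloride, CC(C)(C)[Si](C)(C)Cl
Why: O-Silylation of the lactone enolate gives the ring-fixed ketene acetal as in step 9.

Step 22
Reactants: 38 tert-butyldimethylsilyl ketene acetal of 36
Product: 40 [(1S,2S,4aS,8aR)-1-[5-bromo-2,4-bis(methoxymethoxy)benzyl]-2,4a,5-trimethyl-1,2,4a,7,8,8a-hexahydronaphthalen-1-yl]methanol, via silyl ester 39 (not isolated)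
Conditions: toluene, 110 °C; then LiAlH4, THF, 0 → 25 °C
Reagents that add atoms: none
Why: Ireland–Claisen rearrangement through the same ring-enforced boat as in step 10 closes ring B and sets C8 and C9 by the C6 configuration and the (E)-alkene, and LiAlH4 added to the cooled mixture reduces the silyl ester directly to the primary alcohol at a temperature that leaves the aryl bromide alone.

Step 23
Reactants: 40 the C9 hydroxymethyl aryl bromide
Product: 41 (1S,2S,4aS,8aR)-1-[5-bromo-2,4-bis(methoxymethoxy)benzyl]-2,4a,5-trimethyl-1,2,4a,7,8,8a-hexahydronaphthalene-1-carbaldehyde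
Conditions: Dess–Martin periodinane, CH2Cl2, 0 → 25 °C
Reagents that add atoms: none
Why: Dess–Martin oxidation gives the non-epimerisable aldehyde as in step 12.

Step 24
Reactants: 41 the C9 aldehyde aryl bromide
Product: 43 1-bromo-5-(ΔAv-methyl)-2,4-bis(methoxymethoxy)benzene, via hydrazone 42 (not isolated)
Conditions: N2H4·H2O, KOH, diethylene glycol, 130 → 200 °C
Reagents that add atoms: none
Why: Wolff–Kishner reduction gives the C9 methyl group, and the acetal ethers and the unactivated aryl bromide are stable to hot alkali.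

Step 25
Reactants: 43 1-bromo-5-(ΔAv-methyl)-2,4-bis(methoxymethoxy)benzene
Product: 44 1-bromo-5-(Av-methyl)-2,4-bis(methoxymethoxy)benzene
Conditions: H2 (4 bar), RhCl(PPh3)3 (10 mol%), benzene–EtOH, 40 °C
Reagents that add atoms: none
Why: Selective homogeneous hydrogenation of the C6=C7 alkene as in step 14, with a catalyst that does not cleave the aryl bromide.

Step 26
Reactants: 44 1-bromo-5-(Av-methyl)-2,4-bis(methoxymethoxy)benzene
Product: 46 methyl 5-(Av-methyl)-2,4-bis(methoxymethoxy)benzoate, via aryllithium 45 (not isolated)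
Conditions: t-BuLi, THF, −78 °C; ClCO2Me, −78 → 0 °C
Reagents that add atoms: methyl chloroformate, COC(Cl)=O
Why: Bromine–lithium exchange followed by acylation of the aryllithium with methyl chloroformate installs the ester.

Step 27
Reactants: 46 methyl 5-(Av-methyl)-2,4-bis(methoxymethoxy)benzoate
Product: 47 methyl 5-(Av-methyl)-2,4-dihydroxybenzoate
Conditions: HCl (cat.), MeOH, 40 °C
Reagents that add atoms: none
Why: Acid-catalysed acetal cleavage in methanol removes both methoxymethyl groups, and transesterification of the methyl ester in this solvent is degenerate.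

Step 28
Reactants: 47 methyl 5-(Av-methyl)-2,4-dihydroxybenzoate
Product: 48 methyl 5-(Av-methyl)-2,4-dihydroxy-3-[(E)-(4-nitrophenyl)diazenyl]benzoate
Conditions: 4-O2NC6H4N2BF4, Na2CO3, THF–H2O, 0 °C
Reagents that add atoms: 4-nitrobenzenediazonium tetrafluoroborate, [O-][N+](=O)c1ccc(cc1)[N+]#N.F[B-](F)(F)F
Why: Azo coupling (electrophilic aromatic substitution of the phenoxide by the diazonium ion) can take place only at C3 between the two hydroxyl groups, and alkenes do not react with diazonium ions.

Step 29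
Reactants: 48 the 3-arylazo resorcylate
Product: 49 methyl 3-amino-5-(Av-methyl)-2,4-dihydroxybenzoate
Conditions: Na2S2O4, THF–H2O, 50 °C, argon
Reagents that add atoms: none
Why: Reductive cleavage of the azo group with Na2S2O4 gives the arylamine and leaves alkene and ester untouched.

Step 30
Reactants: 30 3-(Av-methyl)-2-hydroxy-5-methoxy-1,4-benzoquinone; 49 methyl 3-amino-5-(Av-methyl)-2,4-dihydroxybenzoate
Product: 50 nakijiquinone F
Conditions: EtOH, 40 °C, argon, dark
Reagents that add atoms: none
Why: Addition–elimination of the arylamine at the methoxy-bearing carbon C5 of the quinone (aminolysis of a vinylogous ester) forms the C–N bond and gives the target, no stereocentre being involved.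

**Compound list**

1 | 2-methylcyclohex-2-en-1-one | CC1=CCCCC1=O | starting material
2 | 1-methoxy-1-(trimethylsilyloxy)ethene | C=C(OC)O[Si](C)(C)C | starting material
3 | methyl 2-[(1S)-2-methyl-3-(trimethylsilyloxy)cyclohex-2-en-1-yl]acetate | COC(=O)C[C@@H]1CCCC(O[Si](C)(C)C)=C1C | intermediate
4 | (E)-but-2-enal | C/C=C/C=O | starting material
5 | potassium enolate from 3 (not isolated) | COC(=O)C[C@@H]1CCCC(O[K])=C1C | intermediate
6 | chlorozinc enolate from 5 (not isolated) | COC(=O)C[C@@H]1CCCC(O[Zn]Cl)=C1C | intermediate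
7 | chlorozinc aldolate (not isolated) | COC(=O)C[C@@H]1CCCC(=O)[C@@]1(C)[C@H](O[Zn]Cl)/C=C/C | intermediate
8 | methyl 2-[(1S,2R)-2-methyl-3-oxo-2-[(1R,2E)-1-(triethylsilyloxy)but-2-en-1-yl]cyclohexyl]acetate | COC(=O)C[C@@H]1CCCC(=O)[C@@]1(C)[C@H](O[Si](CC)(CC)CC)/C=C/C | intermediate
9 | potassium C3–C4 enolate of 8 (not isolated) | COC(=O)C[C@@H]1CCC=C(O[K])[C@@]1(C)[C@H](O[Si](CC)(CC)CC)/C=C/C | intermediate
10 | methyl 2-[(1S,6R)-6-methyl-6-[(1R,2E)-1-(triethylsilyloxy)but-2-en-1-yl]-5-(trifluoromethylsulfonyloxy)cyclohex-4-en-1-yl]acetate | COC(=O)C[C@@H]1CCC=C(OS(=O)(=O)C(F)(F)F)[C@@]1(C)[C@H](O[Si](CC)(CC)CC)/C=C/C | intermediate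
11 | methyl 2-[(1S,6S)-5,6-dimethyl-6-[(1R,2E)-1-(triethylsilyloxy)but-2-en-1-yl]cyclohex-4-en-1-yl]acetate | COC(=O)C[C@@H]1CCC=C(C)[C@@]1(C)[C@H](O[Si](CC)(CC)CC)/C=C/C | intermediate
12 | tetrabutylammonium alkoxide of desilylated 11 (not isolated) | COC(=O)C[C@@H]1CCC=C(C)[C@@]1(C)[C@H]([O-])/C=C/C.CCCC[N+](CCCC)(CCCC)CCCC | intermediate
13 | (1R,4aS,8aS)-8,8a-dimethyl-1-[(1E)-prop-1-en-1-yl]-1,4,4a,5,6,8a-hexahydro-3H-isochromen-3-one (terpenoid numbering 5S,6R,10S; trans-fused, propenyl trans to the C5 methyl) | C1C(=O)O[C@H](/C=C/C)[C@]2(C)C(C)=CCC[C@@H]12 | intermediate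
14 | 1,2,4,5-tetramethoxybenzene | COc1cc(OC)c(OC)cc1OC | starting material
15 | 2,3,5,6-tetramethoxyphenyllithium (not isolated) | COc1cc(OC)c(OC)c([Li])c1OC | intermediate
16 | (2,3,5,6-tetramethoxyphenyl)methanol | COc1cc(OC)c(OC)c(CO)c1OC | intermediate
17 | 3-(bromomethyl)-1,2,4,5-tetramethoxybenzene | COc1cc(OC)c(OC)c(CBr)c1OC | intermediate
18 | lithium enolate of 13 (not isolated) | C1=C(O[Li])O[C@H](/C=C/C)[C@]2(C)C(C)=CCC[C@@H]12 | intermediate
19 | (1R,4aS,8aS)-8,8a-dimethyl-1-[(1E)-prop-1-en-1-yl]-4-(2,3,5,6-tetramethoxybenzyl)-1,4,4a,5,6,8a-hexahydro-3H-isochromen-3-one, C9 epimers | COc1cc(OC)c(OC)c(CC2C(=O)O[C@H](/C=C/C)[C@]3(C)C(C)=CCC[C@@H]23)c1OC | intermediate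
20 | lithium enolate of 19 (not isolated) | COc1cc(OC)c(OC)c(CC2=C(O[Li])O[C@H](/C=C/C)[C@]3(C)C(C)=CCC[C@@H]23)c1OC | intermediate
21 | tert-butyldimethylsilyl ketene acetal of 19 (precursor of the key step; C5, C6, C10 as in 13) | COc1cc(OC)c(OC)c(CC2=C(O[Si](C)(C)C(C)(C)C)O[C@H](/C=C/C)[C@]3(C)C(C)=CCC[C@@H]23)c1OC | intermediate
22 | tert-butyldimethylsilyl ester of 23 (not isolated) | COc1cc(OC)c(OC)c(C[C@]2(C(=O)O[Si](C)(C)C(C)(C)C)[C@@H](C)C=C[C@]3(C)C(C)=CCC[C@@H]23)c1OC | intermediate
23 | (1S,2S,4aS,8aR)-2,4a,5-trimethyl-1-(2,3,5,6-tetramethoxybenzyl)-1,2,4a,7,8,8a-hexahydronaphthalene-1-carboxylic acid (product of the key step; carboxyl cis to the C5 and C8 methyl groups) | COc1cc(OC)c(OC)c(C[C@]2(C(=O)O)[C@@H](C)C=C[C@]3(C)C(C)=CCC[C@@H]23)c1OC | intermediate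
24 | [(1S,2S,4aS,8aR)-2,4a,5-trimethyl-1-(2,3,5,6-tetramethoxybenzyl)-1,2,4a,7,8,8a-hexahydronaphthalen-1-yl]methanol | COc1cc(OC)c(OC)c(C[C@]2(CO)[C@@H](C)C=C[C@]3(C)C(C)=CCC[C@@H]23)c1OC | intermediate
25 | (1S,2S,4aS,8aR)-2,4a,5-trimethyl-1-(2,3,5,6-tetramethoxybenzyl)-1,2,4a,7,8,8a-hexahydronaphthalene-1-carbaldehyde | COc1cc(OC)c(OC)c(C[C@]2(C=O)[C@@H](C)C=C[C@]3(C)C(C)=CCC[C@@H]23)c1OC | intermediate
26 | hydrazone of 25 (not isolated) | COc1cc(OC)c(OC)c(C[C@]2(C=NN)[C@@H](C)C=C[C@]3(C)C(C)=CCC[C@@H]23)c1OC | intermediate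
27 | 3-(ΔAv-methyl)-1,2,4,5-tetramethoxybenzene | COc1cc(OC)c(OC)c(C[C@]2(C)[C@@H](C)C=C[C@]3(C)C(C)=CCC[C@@H]23)c1OC | intermediate
28 | 3-(Av-methyl)-1,2,4,5-tetramethoxybenzene | COc1cc(OC)c(OC)c(C[C@]2(C)[C@@H](C)CC[C@]3(C)C(C)=CCC[C@@H]23)c1OC | intermediate
29 | 3-(Av-methyl)-2,5-dimethoxy-1,4-benzoquinone | COC1=CC(=O)C(OC)=C(C[C@]2(C)[C@@H](C)CC[C@]3(C)C(C)=CCC[C@@H]23)C1=O | intermediate
30 | 3-(Av-methyl)-2-hydroxy-5-methoxy-1,4-benzoquinone | COC1=CC(=O)C(O)=C(C[C@]2(C)[C@@H](C)CC[C@]3(C)C(C)=CCC[C@@H]23)C1=O | intermediate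
31 | 5-bromo-2,4-dihydroxybenzaldehyde | O=Cc1cc(Br)c(O)cc1O | starting material
32 | 5-bromo-2,4-bis(methoxymethoxy)benzaldehyde | COCOc1cc(OCOC)c(C=O)cc1Br | intermediate
33 | [5-bromo-2,4-bis(methoxymethoxy)phenyl]methanol | COCOc1cc(OCOC)c(CO)cc1Br | intermediate
34 | 1-bromo-5-(bromomethyl)-2,4-bis(methoxymethoxy)benzene | COCOc1cc(OCOC)c(CBr)cc1Br | intermediate
35 | sodium enolate of 13 (not isolated) | C1=C(O[Na])O[C@H](/C=C/C)[C@]2(C)C(C)=CCC[C@@H]12 | intermediate
36 | (1R,4aS,8aS)-4-[5-bromo-2,4-bis(methoxymethoxy)benzyl]-8,8a-dimethyl-1-[(1E)-prop-1-en-1-yl]-1,4,4a,5,6,8a-hexahydro-3H-isochromen-3-one, C9 epimers | COCOc1cc(OCOC)c(CC2C(=O)O[C@H](/C=C/C)[C@]3(C)C(C)=CCC[C@@H]23)cc1Br | intermediate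
37 | lithium enolate of 36 (not isolated) | COCOc1cc(OCOC)c(CC2=C(O[Li])O[C@H](/C=C/C)[C@]3(C)C(C)=CCC[C@@H]23)cc1Br | intermediate
38 | tert-butyldimethylsilyl ketene acetal of 36 | COCOc1cc(OCOC)c(CC2=C(O[Si](C)(C)C(C)(C)C)O[C@H](/C=C/C)[C@]3(C)C(C)=CCC[C@@H]23)cc1Br | intermediate
39 | tert-butyldimethylsilyl ester from 38 (not isolated) | COCOc1cc(OCOC)c(C[C@]2(C(=O)O[Si](C)(C)C(C)(C)C)[C@@H](C)C=C[C@]3(C)C(C)=CCC[C@@H]23)cc1Br | intermediate
40 | [(1S,2S,4aS,8aR)-1-[5-bromo-2,4-bis(methoxymethoxy)benzyl]-2,4a,5-trimethyl-1,2,4a,7,8,8a-hexahydronaphthalen-1-yl]methanol | COCOc1cc(OCOC)c(C[C@]2(CO)[C@@H](C)C=C[C@]3(C)C(C)=CCC[C@@H]23)cc1Br | intermediate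
41 | (1S,2S,4aS,8aR)-1-[5-bromo-2,4-bis(methoxymethoxy)benzyl]-2,4a,5-trimethyl-1,2,4a,7,8,8a-hexahydronaphthalene-1-carbaldehyde | COCOc1cc(OCOC)c(C[C@]2(C=O)[C@@H](C)C=C[C@]3(C)C(C)=CCC[C@@H]23)cc1Br | intermediate
42 | hydrazone of 41 (not isolated) | COCOc1cc(OCOC)c(C[C@]2(C=NN)[C@@H](C)C=C[C@]3(C)C(C)=CCC[C@@H]23)cc1Br | intermediate
43 | 1-bromo-5-(ΔAv-methyl)-2,4-bis(methoxymethoxy)benzene | COCOc1cc(OCOC)c(C[C@]2(C)[C@@H](C)C=C[C@]3(C)C(C)=CCC[C@@H]23)cc1Br | intermediate
44 | 1-bromo-5-(Av-methyl)-2,4-bis(methoxymethoxy)benzene | COCOc1cc(OCOC)c(C[C@]2(C)[C@@H](C)CC[C@]3(C)C(C)=CCC[C@@H]23)cc1Br | intermediate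
45 | aryllithium from 44 (not isolated) | COCOc1cc(OCOC)c(C[C@]2(C)[C@@H](C)CC[C@]3(C)C(C)=CCC[C@@H]23)cc1[Li] | intermediate
46 | methyl 5-(Av-methyl)-2,4-bis(methoxymethoxy)benzoate | COCOc1cc(OCOC)c(C[C@]2(C)[C@@H](C)CC[C@]3(C)C(C)=CCC[C@@H]23)cc1C(=O)OC | intermediate
47 | methyl 5-(Av-methyl)-2,4-dihydroxybenzoate | COC(=O)c1cc(C[C@]2(C)[C@@H](C)CC[C@]3(C)C(C)=CCC[C@@H]23)c(O)cc1O | intermediate
48 | methyl 5-(Av-methyl)-2,4-dihydroxy-3-[(E)-(4-nitrophenyl)diazenyl]benzoate | COC(=O)c1cc(C[C@]2(C)[C@@H](C)CC[C@]3(C)C(C)=CCC[C@@H]23)c(O)c(/N=N/c2ccc(cc2)[N+](=O)[O-])c1O | intermediate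
49 | methyl 3-amino-5-(Av-methyl)-2,4-dihydroxybenzoate | COC(=O)c1cc(C[C@]2(C)[C@@H](C)CC[C@]3(C)C(C)=CCC[C@@H]23)c(O)c(N)c1O | intermediate
50 | nakijiquinone F | COC(=O)c1cc(C[C@]2(C)[C@@H](C)CC[C@]3(C)C(C)=CCC[C@@H]23)c(O)c(NC2=CC(=O)C(O)=C(C[C@]3(C)[C@@H](C)CC[C@]4(C)C(C)=CCC[C@@H]34)C2=O)c1O | target

**Step count and risks**

Total: 30 steps. Longest linear sequence: 16 steps (steps 1–5, 20–29 and 30).

Steps most likely to fail:

1. Step 10. The fully substituted ketene acetal has to reach a twisted boat in which ring A stays trans-fused to the lactone and the arylmethyl group on C9 eclipses the C8 methyl group. If this costs too much, silyl migration from oxygen to carbon or ionisation of the allylic C6–O bond may run ahead of the rearrangement. Fallback: the rearrangement is moved one step back, where C9 still carries hydrogen, and the quaternary centre is made afterwards by alkylation. It sets out from 13: LiN(iPr)2 and t-BuMe2SiCl give the tert-butyldimethylsilyl ketene acetal F1, which should rearrange in hot toluene through the less crowded boat to the silyl ester F2 and, after acidic work-up, give the acid F3 with C8 set as before. Two equivalents of LiN(iPr)2 in THF–DMPU then convert F3 into the dilithium enediolate F4, which is alkylated with 17 on the face away from the C5 and C8 methyl groups (alkylation of a carboxylic acid dianion) and, after acidification, comes back to the route at 23.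

2. Step 1. The 2-methyl group may weaken binding of the enone to the boron catalyst, so that turnover is slow and an unselective silyl-cation-catalysed addition erodes the enantiomeric purity. Fallback: C10 is set by reduction and chirality transfer. From 1, CBS reduction ((R)-2-methyl-CBS-oxazaborolidine, BH3·SMe2) gives (S)-2-methylcyclohex-2-en-1-ol F5. Johnson–Claisen rearrangement with trimethyl orthoacetate (propionic acid cat., 140 °C) moves the configuration suprafacially to C10 and gives methyl 2-[(1S)-2-methylcyclohex-2-en-1-yl]acetate F6. Hydroboration–oxidation (BH3·SMe2; NaBO3) gives the secondary alcohol F7, Dess–Martin oxidation gives the ketone F8, and Me3SiCl, NaI and Et3N in MeCN give the more substituted silyl enol ether, which is 3.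

3. Step 30. The amino group is flanked by two hydrogen-bonded hydroxyl groups and is a weak nucleophile, so substitution of the methoxy group may be slow enough for electron transfer between aminophenol and quinone, or ring closure of an ortho hydroxyl group onto the quinone, to take over. Fallback: the electrophile is changed from the vinylogous ester to the vinylogous acid, which condenses with arylamines under acid catalysis. From 30, KOH in aqueous dioxane at 60 °C gives the 2,5-dihydroxyquinone F9. F9 and 49 in EtOH with AcOH at 60 °C should condense at the unhindered C5 position with loss of water and come back to the route at 50.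

**Further compounds**

F1 | step 10 | tert-butyldimethylsilyl ketene acetal of lactone 13 | C1=C(O[Si](C)(C)C(C)(C)C)O[C@H](/C=C/C)[C@]2(C)C(C)=CCC[C@@H]12
F2 | step 10 | tert-butyldimethylsilyl (1S,2S,4aS,8aS)-2,4a,5-trimethyl-1,2,4a,7,8,8a-hexahydronaphthalene-1-carboxylate | CC(C)(C)[Si](C)(C)OC(=O)[C@H]1[C@@H](C)C=C[C@]2(C)C(C)=CCC[C@@H]12
F3 | step 10 | (1S,2S,4aS,8aS)-2,4a,5-trimethyl-1,2,4a,7,8,8a-hexahydronaphthalene-1-carboxylic acid | OC(=O)[C@H]1[C@@H](C)C=C[C@]2(C)C(C)=CCC[C@@H]12
F4 | step 10 | dilithium enediolate of acid F3 | [Li]OC(O[Li])=C1[C@@H](C)C=C[C@]2(C)C(C)=CCC[C@@H]12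
F5 | step 1 | (S)-2-methylcyclohex-2-en-1-ol | O[C@H]1CCCC=C1C
F6 | step 1 | methyl 2-[(1S)-2-methylcyclohex-2-en-1-yl]acetate | COC(=O)C[C@@H]1CCCC=C1C
F7 | step 1 | methyl 2-[(1S)-3-hydroxy-2-methylcyclohexyl]acetate (mixture at the two new centres) | COC(=O)C[C@@H]1CCCC(O)C1C
F8 | step 1 | methyl 2-[(1S)-2-methyl-3-oxocyclohexyl]acetate (mixture at the methyl-bearing carbon) | COC(=O)C[C@@H]1CCCC(=O)C1C
F9 | step 30 | 3-(Av-methyl)-2,5-dihydroxy-1,4-benzoquinone | OC1=CC(=O)C(O)=C(C[C@]2(C)[C@@H](C)CC[C@]3(C)C(C)=CCC[C@@H]23)C1=O
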